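**Retrosynthetic overview**
- Target ⇒ global hydrogenolysis of a per-benzylated precursor; both vanilloyl esters come from one double O-acylation of a 4,5-diol with O-benzylvanilloyl chloride (arene built from catechol).
- The C4 carbinol ⇒ C4 ketone (carried as a dimethyl ketal), reduced under direction of the free 5-OH after the lactone is opened.
- Cyclohexane ring, quaternary C1 and the 1,5-lactone ⇒ one transannular benzilic ester ring contraction of a C2-symmetric 4,6-dihydroxycycloheptane-1,2-dione (key step).
- Dione ⇒ cycloheptene (ring-closing metathesis) ⇒ C2-symmetric diene diol from two-directional enantioselective allylation of dihydroxyacetone dimethyl ketal.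
- Ring order: seven-membered carbocycle first (metathesis), then six-membered carbocycle and γ-lactone together (ring contraction); the two arene rings are carried intact from catechol.

Assumption: quinic acid numbering is used for all cyclohexane compounds (C1 bears the carboxyl; the target SMILES puts the free secondary OH at C3, cis to the C4 ester, and the esters at C4 and C5); dihydroxyacetone is sold as its dimer, which reacts as the monomer.

Step 1
Reactants: 1 1,3-dihydroxyacetone
Product: 2 2,2-dimethoxypropane-1,3-diol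
Conditions: HC(OMe)3, TsOH·H2O (cat.), MeOH, rt
Reagents that add atoms: trimethyl orthoformate COC(OC)OC
Why: Acid-catalysed ketalisation with orthoformate as water scavenger masks the ketone and gives an achiral, non-enolisable diol for the two-directional allylation; no stereocentre is formed.

Step 2
Reactants: 2 2,2-dimethoxypropane-1,3-diol; 3 allyl acetate
Product: 4 (4R,6R)-5,5-dimethoxynona-1,8-diene-4,6-diol
Conditions: [Ir(cod)Cl]2 (5 mol%), (R)-Cl,MeO-BIPHEP (10 mol%), 4-chloro-3-nitrobenzoic acid (20 mol%), Cs2CO3 (40 mol%), 3 (excess, two equivalents consumed), 1,4-dioxane, 90 °C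
Reagents that add atoms: allyl acetate CC(=O)OCC=C
Why: Krische-type iridium-catalysed transfer-hydrogenative C-allylation of both primary alcohols, each taking one allyl unit from its own equivalent of 3 (the second equivalent is the entry above), a reaction type established on propane-1,3-diol and 2,2-disubstituted propane-1,3-diols; each carbinol centre is set by the chiral catalyst and the second allylation amplifies the ee, giving the C2-symmetric (4R,6R) diol (ligand sense assumed by analogy with propane-1,3-diol and checked by Mosher analysis; the other ligand enantiomer gives the mirror series).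

Step 3
Reactants: 4 (4R,6R)-5,5-dimethoxynona-1,8-diene-4,6-diol
Product: 5 (4R,6R)-5,5-dimethoxy-4,6-bis(triethylsilyloxy)nona-1,8-diene
Conditions: Et3SiCl, imidazole, DMAP (cat.), DMF, 40 °C
Reagents that add atoms: chlorotriethylsilane CC[Si](Cl)(CC)CC
Why: Standard silyl ether formation protects both carbinols against the later diol oxidation and stores them as fluoride-releasable alkoxides; no stereocentre is touched.

Step 4
Reactants: 5 (4R,6R)-5,5-dimethoxy-4,6-bis(triethylsilyloxy)nona-1,8-diene
Product: 6 (4R,6R)-5,5-dimethoxy-4,6-bis(triethylsilyloxy)cyclohept-1-ene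
Conditions: second-generation Grubbs catalyst RuCl2(=CHPh)(PCy3)(H2IMes) (3 mol%), CH2Cl2 (0.01 M), 40 °C
Reagents that add atoms: none
Why: Ring-closing metathesis of a 1,8-diene to a cycloheptene, driven by loss of ethene and helped by the gem-dimethoxy and flanking silyloxy substituents; no stereocentre is formed.

Step 5
Reactants: 6 (4R,6R)-5,5-dimethoxy-4,6-bis(triethylsilyloxy)cyclohept-1-ene
Product: 7 (1R,2S,4R,6R)-5,5-dimethoxy-4,6-bis(triethylsilyloxy)cycloheptane-1,2-diol
Conditions: OsO4 (2 mol%), N-methylmorpholine N-oxide, acetone/H2O, rt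
Reagents that add atoms: N-methylmorpholine N-oxide C[N+]1([O-])CCOCC1; water O
Why: Upjohn syn-dihydroxylation; the two alkene faces are homotopic in the C2-symmetric ring, so a single cis-diol forms and both new centres disappear again in step 6.

Step 6
Reactants: 7 (1R,2S,4R,6R)-5,5-dimethoxy-4,6-bis(triethylsilyloxy)cycloheptane-1,2-diol
Product: 8 (4R,6R)-5,5-dimethoxy-4,6-bis(triethylsilyloxy)cycloheptane-1,2-dione
Conditions: DMSO, (CF3CO)2O, CH2Cl2, −78 °C; then Et3N, −78 to −20 °C
Reagents that add atoms: none
Why: Activated-DMSO (Swern-type) oxidation of a vicinal diol to the 1,2-dione without C–C cleavage; the silyloxy centres are β to the carbonyls and are not epimerised, and the cold base quench limits β-elimination.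

Step 7
Reactants: 8 (4R,6R)-5,5-dimethoxy-4,6-bis(triethylsilyloxy)cycloheptane-1,2-dione
Product: 11 (1S,3R,5R)-1,3-dihydroxy-4,4-dimethoxy-6-oxabicyclo[3.2.1]octan-7-one, via diol-dione 9 (not isolated), via bridged hemiketal 10 (not isolated)
Conditions: Bu4NF/AcOH (1:1, 2.4 equiv), THF, 0 °C; then DBU (0.3 equiv), 0 °C to rt; NH4Cl quench
Reagents that add atoms: none
Why: Proposed new method: a fluoride-triggered, hydroxyl-relayed transannular benzilic ester ring contraction – buffered desilylation frees the two homotopic hydroxyls, one adds across the ring to the distal carbonyl (five-membered hemiketal 10, which also blocks retro-aldol cleavage), and catalytic DBU makes the hemiketal oxygen push a 1,2-shift of the ring CH2 onto the neighbouring ketone, contracting the seven-membered ring to the cyclohexane and turning the hemiketal carbon into the lactone carbonyl; the lactone can only bridge C1 and C5 on one face, so the carboxyl is cis to O5 and the tertiary OH cis to O3, and C2 symmetry makes both hydroxyls give the same product, so C1 is set without a selectivity question; the closest known chemistry is the alkoxide-mediated benzilic ester rearrangement of 1,2-diketones and the base-promoted α-ketol shift, not yet shown with a transannular hydroxyl as the internal alkoxide on a cycloheptane-1,2-dione.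

Step 8
Reactants: 11 (1S,3R,5R)-1,3-dihydroxy-4,4-dimethoxy-6-oxabicyclo[3.2.1]octan-7-one
Product: 12 (1S,3R,5R)-1,3-bis(benzyloxy)-4,4-dimethoxy-6-oxabicyclo[3.2.1]octan-7-one
Conditions: NaH, BnBr, Bu4NI (cat.), DMF, 0 °C to rt
Reagents that add atoms: benzyl bromide BrCc1ccccc1
Why: Exhaustive Williamson benzylation; the lactone keeps O5 masked, so the two oxygens that must end as free OH (O1 and O3) are the only ones benzylated, and O3 (trans to the lactone carbonyl) cannot translactonise.

Step 9
Reactants: 12 (1S,3R,5R)-1,3-bis(benzyloxy)-4,4-dimethoxy-6-oxabicyclo[3.2.1]octan-7-one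
Product: 14 benzyl (1R,3R,5R)-1,3-bis(benzyloxy)-5-hydroxy-4,4-dimethoxycyclohexane-1-carboxylate, via lithium carboxylate 13 (not isolated)
Conditions: LiOH (1.05 equiv), THF/H2O, 0 °C; evaporate; BnBr, DMF, rt
Reagents that add atoms: lithium hydroxide [Li+].[OH-]; benzyl bromide BrCc1ccccc1
Why: Lactone saponification then carboxylate O-alkylation (the carboxylate is never acidified, so it cannot relactonise) frees only the 5-OH; the ketone is still masked, so no α-centre can epimerise under base.

Step 10
Reactants: 14 benzyl (1R,3R,5R)-1,3-bis(benzyloxy)-5-hydroxy-4,4-dimethoxycyclohexane-1-carboxylate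
Product: 16 benzyl (1R,3R,4S,5R)-1,3-bis(benzyloxy)-4,5-dihydroxycyclohexane-1-carboxylate, via 4-oxo ester 15 (not isolated)
Conditions: CF3CO2H/H2O 9:1, CH2Cl2, 0 °C; evaporate; Me4NBH(OAc)3, MeCN/AcOH, −30 °C
Reagents that add atoms: water O
Why: Ketal hydrolysis followed by hydroxyl-directed triacetoxyborohydride reduction (Evans–Saksena type); the 5-O–B species delivers hydride to the face of C4 syn to O5, so the new 4-OH is trans to 5-OH and cis to 3-OBn (quinic configuration), reinforced by attack anti to the axial 3-benzyloxy group.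

Step 11
Reactants: 17 catechol
Product: 18 2-methoxyphenol
Conditions: MeI (1.0 equiv), K2CO3, acetone, reflux; distil
Reagents that add atoms: iodomethane CI
Why: Williamson mono-O-methylation with one equivalent of electrophile; unreacted catechol and the dimethyl ether are removed by distillation.

Step 12
Reactants: 18 2-methoxyphenol
Product: 20 1-(benzyloxy)-4-bromo-2-methoxybenzene, via 4-bromo-2-methoxyphenol 19 (not isolated)
Conditions: NBS, MeCN, 0 °C; then K2CO3, BnBr (excess), 60 °C; recrystallise
Reagents that add atoms: N-bromosuccinimide O=C1CCC(=O)N1Br; benzyl bromide BrCc1ccccc1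
Why: Electrophilic bromination goes para to the free hydroxyl (the stronger donor), then Williamson benzylation in the same pot protects the phenol with a group removed in the final hydrogenolysis.

Step 13
Reactants: 20 1-(benzyloxy)-4-bromo-2-methoxybenzene
Product: 22 4-(benzyloxy)-3-methoxybenzoic acid, via [4-(benzyloxy)-3-methoxyphenyl]lithium 21 (not isolated)
Conditions: n-BuLi, THF, −78 °C; CO2; aq. HCl
Reagents that add atoms: carbon dioxide O=C=O
Why: Bromine–lithium exchange and carboxylation of the aryllithium give the protected vanillic acid with the carboxyl para to the benzyloxy group.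

Step 14
Reactants: 16 benzyl (1R,3R,4S,5R)-1,3-bis(benzyloxy)-4,5-dihydroxycyclohexane-1-carboxylate; 22 4-(benzyloxy)-3-methoxybenzoic acid
Product: 24 benzyl (1S,3R,4R,5R)-1,3-bis(benzyloxy)-4,5-bis{[4-(benzyloxy)-3-methoxybenzoyl]oxy}cyclohexane-1-carboxylate, via 4-(benzyloxy)-3-methoxybenzoyl chloride 23 (not isolated)
Conditions: 22 (2.6 equiv), (COCl)2, DMF (cat.), CH2Cl2, rt; evaporate; then 16, pyridine, DMAP (cat.), CH2Cl2, 0 to 40 °C
Reagents that add atoms: none
Why: Acid chloride formation and DMAP-catalysed acylation of the only two free hydroxyls (the trans-diequatorial 4,5-diol; O1 and O3 are benzylated), so regiochemistry is fixed by protection and acyl migration between O4 and O5 is irrelevant.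

Step 15
Reactants: 24 benzyl (1S,3R,4R,5R)-1,3-bis(benzyloxy)-4,5-bis{[4-(benzyloxy)-3-methoxybenzoyl]oxy}cyclohexane-1-carboxylate
Product: 25 Burkinabin C, (1S,3R,4R,5R)-1,3-dihydroxy-4,5-bis[(4-hydroxy-3-methoxybenzoyl)oxy]cyclohexane-1-carboxylic acid
Conditions: H2 (1 atm), Pd(OH)2 on carbon, THF/EtOAc, rt; reverse-phase purification below pH 5
Reagents that add atoms: none
Why: Neutral hydrogenolysis removes all five benzyl groups (two aryl ethers, two alkyl ethers, one ester) at once without base, so the 4-O-acyl group does not migrate to the cis 3-OH; no stereocentre is affected.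

**Compound list**
1 | 1,3-dihydroxyacetone | OCC(=O)CO | starting material
2 | 2,2-dimethoxypropane-1,3-diol | COC(CO)(CO)OC | intermediate
3 | allyl acetate | CC(=O)OCC=C | starting material
4 | (4R,6R)-5,5-dimethoxynona-1,8-diene-4,6-diol | C=CC[C@@H](O)C(OC)(OC)[C@H](O)CC=C | intermediate
5 | (4R,6R)-5,5-dimethoxy-4,6-bis(triethylsilyloxy)nona-1,8-diene | C=CC[C@@H](O[Si](CC)(CC)CC)C(OC)(OC)[C@H](O[Si](CC)(CC)CC)CC=C | intermediate
6 | (4R,6R)-5,5-dimethoxy-4,6-bis(triethylsilyloxy)cyclohept-1-ene | C1[C@@H](O[Si](CC)(CC)CC)C(OC)(OC)[C@H](O[Si](CC)(CC)CC)CC=C1 | intermediate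
7 | (1R,2S,4R,6R)-5,5-dimethoxy-4,6-bis(triethylsilyloxy)cycloheptane-1,2-diol | C1[C@@H](O[Si](CC)(CC)CC)C(OC)(OC)[C@H](O[Si](CC)(CC)CC)C[C@@H](O)[C@H]1O | intermediate
8 | (4R,6R)-5,5-dimethoxy-4,6-bis(triethylsilyloxy)cycloheptane-1,2-dione | C1[C@@H](O[Si](CC)(CC)CC)C(OC)(OC)[C@H](O[Si](CC)(CC)CC)CC(=O)C1=O | intermediate
9 | (4R,6R)-4,6-dihydroxy-5,5-dimethoxycycloheptane-1,2-dione | C1[C@@H](O)C(OC)(OC)[C@H](O)CC(=O)C1=O | intermediate (not isolated)
10 | (1R,3R,5R)-1,3-dihydroxy-4,4-dimethoxy-8-oxabicyclo[3.2.1]octan-7-one (bridged hemiketal of 9) | O=C1C[C@H]2O[C@]1(O)C[C@@H](O)C2(OC)OC | intermediate (not isolated)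
11 | (1S,3R,5R)-1,3-dihydroxy-4,4-dimethoxy-6-oxabicyclo[3.2.1]octan-7-one (1,5-lactone of the 4-ketal of 4-dehydroquinic acid) | C1[C@@H](O)C(OC)(OC)[C@H]2C[C@]1(O)C(=O)O2 | intermediate
12 | (1S,3R,5R)-1,3-bis(benzyloxy)-4,4-dimethoxy-6-oxabicyclo[3.2.1]octan-7-one | C1[C@@H](OCc3ccccc3)C(OC)(OC)[C@H]2C[C@]1(OCc4ccccc4)C(=O)O2 | intermediate
13 | lithium (1R,3R,5R)-1,3-bis(benzyloxy)-5-hydroxy-4,4-dimethoxycyclohexane-1-carboxylate | C1[C@@H](OCc2ccccc2)C(OC)(OC)[C@H](O)C[C@]1(OCc3ccccc3)C(=O)[O-].[Li+] | intermediate (not isolated)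
14 | benzyl (1R,3R,5R)-1,3-bis(benzyloxy)-5-hydroxy-4,4-dimethoxycyclohexane-1-carboxylate | C1[C@@H](OCc2ccccc2)C(OC)(OC)[C@H](O)C[C@]1(OCc3ccccc3)C(=O)OCc4ccccc4 | intermediate
15 | benzyl (1R,3R,5R)-1,3-bis(benzyloxy)-5-hydroxy-4-oxocyclohexane-1-carboxylate | C1[C@@H](OCc2ccccc2)C(=O)[C@H](O)C[C@]1(OCc3ccccc3)C(=O)OCc4ccccc4 | intermediate (not isolated)
16 | benzyl (1R,3R,4S,5R)-1,3-bis(benzyloxy)-4,5-dihydroxycyclohexane-1-carboxylate (benzyl 1,3-di-O-benzylquinate) | C1[C@@H](OCc2ccccc2)[C@@H](O)[C@H](O)C[C@]1(OCc3ccccc3)C(=O)OCc4ccccc4 | intermediate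
17 | catechol | Oc1ccccc1O | starting material
18 | 2-methoxyphenol | COc1ccccc1O | intermediate
19 | 4-bromo-2-methoxyphenol | COc1cc(Br)ccc1O | intermediate (not isolated)
20 | 1-(benzyloxy)-4-bromo-2-methoxybenzene | COc1cc(Br)ccc1OCc1ccccc1 | intermediate
21 | [4-(benzyloxy)-3-methoxyphenyl]lithium | [Li]c1ccc(OCc2ccccc2)c(OC)c1 | intermediate (not isolated)
22 | 4-(benzyloxy)-3-methoxybenzoic acid | COc1cc(C(=O)O)ccc1OCc1ccccc1 | intermediate
23 | 4-(benzyloxy)-3-methoxybenzoyl chloride | COc1cc(C(Cl)=O)ccc1OCc1ccccc1 | intermediate (not isolated)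
24 | benzyl (1S,3R,4R,5R)-1,3-bis(benzyloxy)-4,5-bis{[4-(benzyloxy)-3-methoxybenzoyl]oxy}cyclohexane-1-carboxylate | C1[C@@H](OCc2ccccc2)[C@@H](OC(=O)c2ccc(OCc3ccccc3)c(OC)c2)[C@H](OC(=O)c2ccc(OCc3ccccc3)c(OC)c2)C[C@]1(OCc2ccccc2)C(=O)OCc2ccccc2 | intermediate
25 | Burkinabin C, (1S,3R,4R,5R)-1,3-dihydroxy-4,5-bis[(4-hydroxy-3-methoxybenzoyl)oxy]cyclohexane-1-carboxylic acid | COc1cc(C(=O)O[C@@H]2[C@H](O)C[C@@](O)(C(=O)O)C[C@H]2OC(=O)c2ccc(O)c(OC)c2)ccc1O | target

**Totals**
Total step count: 15. Longest linear sequence: 12 steps (steps 1–10, 14, 15); the arene arm is 3 steps (11–13).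

**Three steps most likely to fail**

Step 7 (the proposed ring contraction). The risks are β-elimination or retro-aldol cleavage of the free hydroxy-dione 9 before the shift, or a hemiketal that does not rearrange under mild base. The fallback sets out from 8 and comes back at 11 using known chemistry only, and it avoids the free hydroxy-dione altogether. The still-silylated dione 8 is treated with KOH in aqueous 1,4-dioxane at 0 °C to rt (classical hydroxide-mediated benzilic acid rearrangement of a cycloalkane-1,2-dione) and acidified cold to pH 4. This gives the ring-contracted acid (3R,5R)-1-hydroxy-4,4-dimethoxy-3,5-bis(triethylsilyloxy)cyclohexane-1-carboxylic acid F1, in which C1 is not a stereocentre because the two ring arms are identical. Desilylation with Bu4NF/AcOH in THF gives the acid (3R,5R)-1,3,5-trihydroxy-4,4-dimethoxycyclohexane-1-carboxylic acid F2. F2 is lactonised with EDC·HCl and DMAP in CH2Cl2/DMF; only the hydroxyl cis to the carboxyl can reach it, and since C1 of F2 is not a stereocentre this closure gives 11 as the only γ-lactone. Stereocontrol at C1 thus moves from the rearrangement to a separate lactonisation.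

Step 2 (two-directional allylation of the α,α-dimethoxy diol). The risks are slow alcohol dehydrogenation next to the ketal, stalling at the mono-adduct, or catalyst inhibition by the chelating substrate. The fallback sets out from 2 and comes back at 4. Both alcohols are oxidised under Swern conditions to the non-enolisable dialdehyde 2,2-dimethoxypropanedial F3, which is added cold, without isolation, to two equivalents of B-allyldiisopinocampheylborane (the enantiomer giving R carbinols). Oxidative work-up gives 4. This replaces the catalytic alcohol C–H allylation by stoichiometric reagent-controlled allylboration of preformed aldehydes.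

Step 10 (late ketal hydrolysis and directed reduction). The risks are slow hydrolysis of the doubly α-oxygenated ketal, acid-catalysed relactonisation of the free 5-OH onto the benzyl ester, enolisation of the α-oxygenated ketone, or poor hydride delivery. The fallback sets out from 14 and comes back at 24. The 5-OH of 14 is first acylated with acid chloride 23 (pyridine, DMAP) to give benzyl (1S,3R,5R)-1,3-bis(benzyloxy)-5-{[4-(benzyloxy)-3-methoxybenzoyl]oxy}-4,4-dimethoxycyclohexane-1-carboxylate F4, which cannot lactonise. Ketal hydrolysis then gives the ketone benzyl (1S,3R,5R)-1,3-bis(benzyloxy)-5-{[4-(benzyloxy)-3-methoxybenzoyl]oxy}-4-oxocyclohexane-1-carboxylate F5. Reduction with NaBH4/CeCl3·7H2O at −78 °C, under substrate control (hydride anti to the axial 3-benzyloxy group), gives the alcohol benzyl (1S,3R,4R,5R)-1,3-bis(benzyloxy)-5-{[4-(benzyloxy)-3-methoxybenzoyl]oxy}-4-hydroxycyclohexane-1-carboxylate F6. Any acyl shift between O5 and O4 at this stage is harmless, because a second acylation with 23 gives 24 either way.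

**Further compounds**
F1 | step 7 | (3R,5R)-1-hydroxy-4,4-dimethoxy-3,5-bis(triethylsilyloxy)cyclohexane-1-carboxylic acid | C1[C@@H](O[Si](CC)(CC)CC)C(OC)(OC)[C@H](O[Si](CC)(CC)CC)CC1(O)C(=O)O
F2 | step 7 | (3R,5R)-1,3,5-trihydroxy-4,4-dimethoxycyclohexane-1-carboxylic acid | C1[C@@H](O)C(OC)(OC)[C@H](O)CC1(O)C(=O)O
F3 | step 2 | 2,2-dimethoxypropanedial | O=CC(OC)(OC)C=O
F4 | step 10 | benzyl (1S,3R,5R)-1,3-bis(benzyloxy)-5-{[4-(benzyloxy)-3-methoxybenzoyl]oxy}-4,4-dimethoxycyclohexane-1-carboxylate | C1[C@@H](OCc2ccccc2)C(OC)(OC)[C@H](OC(=O)c2ccc(OCc3ccccc3)c(OC)c2)C[C@]1(OCc2ccccc2)C(=O)OCc2ccccc2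
F5 | step 10 | benzyl (1S,3R,5R)-1,3-bis(benzyloxy)-5-{[4-(benzyloxy)-3-methoxybenzoyl]oxy}-4-oxocyclohexane-1-carboxylate | C1[C@@H](OCc2ccccc2)C(=O)[C@H](OC(=O)c2ccc(OCc3ccccc3)c(OC)c2)C[C@]1(OCc2ccccc2)C(=O)OCc2ccccc2
F6 | step 10 | benzyl (1S,3R,4R,5R)-1,3-bis(benzyloxy)-5-{[4-(benzyloxy)-3-methoxybenzoyl]oxy}-4-hydroxycyclohexane-1-carboxylate | C1[C@@H](OCc2ccccc2)[C@@H](O)[C@H](OC(=O)c2ccc(OCc3ccccc3)c(OC)c2)C[C@]1(OCc2ccccc2)C(=O)OCc2ccccc2
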